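In a one-step world the substrate would give one peak. Here the open intermediate splits between two peaks, trapped intermediate and product, and that split is what is asked.

| flask | substrate | coupling partner | capture agent | free catalyst | second catalyst | remark | time |
|---|---|---|---|---|---|---|---|
| noon | 11 mM | 2 equiv | 11 mM | 2.5 mol% | 0.14 mol% | run made earlier |  |
| spring | 11 mM | 1.3 equiv | 11 mM | 2.5 mol% | 0.14 mol% | run made earlier |  |
| dawn | 11 mM | 3 equiv | 11 mM | 2.5 mol% | 0.14 mol% | run made earlier |  |
| oak | 11 mM (fed, over 30 h) | 2.00 equiv | 11.0 mM | 2.5 mol% | 0.14 mol% | all else is in the flask from the start; the feed brings no volume worth counting | 40 h |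
| alder | 11 mM | 2.00 equiv (fed, over 30 h) | 11.0 mM | 2.5 mol% | 0.14 mol% | all else is in the flask from the start; the feed brings no volume worth counting | 40 h |
| birch | 11 mM | 2.00 equiv | 11.0 mM | 2.5 mol% | 0.14 mol% | everything together at the start | 40 h |

| run | time / h | trapped intermediate / % | product / % |
|---|---|---|---|
| noon | 2.00 | 3.6 | 4.1 |
| noon | 3.00 | 6.8 | 7.3 |
| noon | 4.00 | 9.1 | 9.0 |
| noon | 6.00 | 14.5 | 14.3 |
| noon | 10.0 | 23.1 | 22.6 |
| noon | 15.0 | 29.7 | 33.1 |
| noon | 25.0 | 36.8 | 49.2 |
| spring | 2.00 | 3.7 | 3.2 |
| spring | 3.00 | 7.0 | 4.8 |
| spring | 4.00 | 9.6 | 5.5 |
| spring | 6.00 | 15.7 | 9.1 |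
| spring | 10.0 | 25.0 | 15.2 |
| spring | 15.0 | 32.3 | 22.1 |
| spring | 25.0 | 40.8 | 33.1 |
| dawn | 3.00 | 6.5 | 10.3 |
| dawn | 6.00 | 13.8 | 20.9 |
| dawn | 10.0 | 20.7 | 33.7 |
| dawn | 15.0 | 26.4 | 48.1 |
| dawn | 20.0 | 28.7 | 59.4 |
| dawn | 25.0 | 29.8 | 65.7 |

(each reading ± 0.3 percentage points)

- what was read earlier has a scatter of 0.3 percentage points, one standard deviation
- steps under discussion: substrate + free catalyst <-> free catalyst + open intermediate; second catalyst + open intermediate <-> catalyst intermediate; coupling partner + catalyst intermediate -> second catalyst + product; open intermediate + capture agent -> trapped intermediate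

* which flask leads in amount of trapped intermediate, in percent of the substrate charged ("all alike" within 1.5 percentage points) (oak / alder / birch / all alike)
* how much trapped intermediate is there at the end, in percent of the substrate charged: oak
* how much trapped intermediate is there at the end, in percent of the substrate charged: alder
* how much trapped intermediate is there at the end, in percent of the substrate charged: birch

1. Dividing the trapping rate by the product rate removes time. The ratio is taken to follow [capture agent]/[coupling partner]. In the earlier runs [capture agent] starts equal to the substrate charge, so its remaining fraction is one minus the trapped fraction.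

2. My own reckoning uses a selectivity factor, the partition number Γ. At 25.0 h the three runs average 1.85, where Γ is the partner equivalents times the logarithm of starting over present [capture agent], per product fraction.

3. Let s be Γ over the mean partner equivalents. At full conversion, the logarithm of starting over final [capture agent] equals s times the product fraction. Oak's fed pool lies outside these batch runs, so Γ is not applied to it.

4. What must be known well? The scatter is 0.3 percentage points on a product peak of 49.2 %. Reading Γ at 10.0 h gives 2.28, which moves the reckoning for alder by 4.5 points. Taking alder's mean partner as the full charge instead of half moves that reckoning by 14 points. The mean partner therefore moves the reckoning for alder more than the reading time of Γ does.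

5. With half the charge as the mean, alder has s = 1.85, and my reckoning gives 56.0 % trapped.

6. The forecast has a different figure for alder from my reckoning: alder leads, with oak 27 %, alder 52 %, birch 39 %, on the ground that “partner starts scarce, so the pool stays high and trapping dominates early”.

    substrate + free catalyst ⇌ free catalyst + open intermediate (K = 1.10, k = 23.0 /M/min)
    second catalyst + open intermediate ⇌ catalyst intermediate (K = 2500 /M, k = 11000 /M/min)
    coupling partner + catalyst intermediate → second catalyst + product (k = 15.0 /M/min)
    open intermediate + capture agent → trapped intermediate (k = 0.130 /M/min)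

The leader is alder with 51.1 %, against oak 26.0 % and birch 38.3 %, so the forecast holds and my 56.0 % stands high. By 4.00 h alder's trapping step has 20 % of its turnover up to 40 h behind it, more than the 1.8 % of the binding of open intermediate to second catalyst. At 30.0 h, with a mean [coupling partner] of 9.79 mM up to then, alder has Γ = 1.94. A run of alder outside 47 % to 57 % would contradict the forecast; the nearest capture agent charges that move alder by 5 points are 9.34 mM and 12.9 mM. For alder's neighbour with 19 mM capture agent, the same s gives 71.7 % trapped; the computed flask holds 67.3 % at the end.

(The runs are calculated with constants of no real substance.)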